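**Retrosynthetic overview**
- The target comes from a penta-silylated oxan-4-ol by global desilylation; the axial C4–OH comes from equatorial hydride attack on the oxan-4-one.
- The oxane is the only ring and is formed last: a δ-hydroxy (Z)-enol carbamate condenses with a 4-silyloxybenzaldehyde to an oxocarbenium ion that closes 6-endo (O1–C2 and C2–C3).
- C4–C5: the α-lithiated enol carbamate (acyl anion equivalent of C4) opens an (S)-terminal epoxide that carries C5, C6 and the arylethyl chain.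
- Key bond C3'–C4': a titanated 5-aryl-pentadienyl carbamate acts as the homoenolate of the future C4 carbonyl and adds through its γ-carbon to 4-arylbutanal, setting C3' and C4' together.
- All four aryl groups come from two bought silyl-protected building blocks (an aryl iodide and an aryl aldehyde).

Assumption: the target is exactly the stereoisomer in the given SMILES, (2S,3S,4S,6S)-3-[(1E,3R,4S)-4-hydroxy-1,7-bis(4-hydroxyphenyl)hept-1-en-3-yl]-2-(4-hydroxyphenyl)-6-[2-(4-hydroxyphenyl)ethyl]oxan-4-ol.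

Notation: ring atoms O1, C2–C6; side chain C1'–C7' (C3' on C3, C4' carries OH). TBS = tert-butyldimethylsilyl; Cb = N,N-diisopropylcarbamoyl.

**Step 1**
Reactants: 1 tert-butyl(4-iodophenoxy)dimethylsilane; 2 but-3-en-1-ol
Product: 3 4-[4-(TBSO)phenyl]butanal
Conditions: Pd(OAc)2 (3 mol %), Bu4NCl, NaHCO3, DMF, 50 °C
Reagents that add atoms: none
Why: Heck arylation of the terminal alkene under Jeffery conditions followed by palladium hydride chain-walking to the carbinol carbon gives the saturated aldehyde directly; no stereocentre is formed.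

**Step 2**
Reactants: 3 4-[4-(TBSO)phenyl]butanal
Product: 6 (2S)-2-{2-[4-(TBSO)phenyl]ethyl}oxirane, via α-chloro aldehyde 4 (not isolated), via chlorohydrin 5 (not isolated)
Conditions: (R)-2-[diphenyl(trimethylsilyloxy)methyl]pyrrolidine (10 mol %), N-chlorosuccinimide, CH2Cl2, 0 °C; then NaBH4, MeOH, 0 °C; then NaH, THF, 0 °C to rt
Reagents that add atoms: none
Why: Enamine-catalysed α-chlorination, in which the bulky group of the (R)-catalyst shields one enamine face, gives the (R)-chloride; reduction and intramolecular Williamson closure (SN2, inversion at the C–Cl carbon) then give the (S)-epoxide, the future C6.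

**Step 3**
Reactants: 7 4-(TBSO)benzaldehyde; 8 ethyl (2E)-4-(diethoxyphosphoryl)but-2-enoate
Product: 9 ethyl (2E,4E)-5-[4-(TBSO)phenyl]penta-2,4-dienoate
Conditions: LiN(SiMe3)2, THF, −78 °C to 0 °C; aq NH4Cl
Reagents that add atoms: none
Why: Vinylogous Horner–Wadsworth–Emmons olefination with a stabilised phosphonate anion gives the (E,E)-dienoate; the non-nucleophilic base leaves the aryl silyl ether intact.

**Step 4**
Reactants: 9 ethyl (2E,4E)-5-[4-(TBSO)phenyl]penta-2,4-dienoate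
Product: 10 (2E,4E)-5-[4-(TBSO)phenyl]penta-2,4-dien-1-ol
Conditions: i-Bu2AlH (2.2 equiv), CH2Cl2, −78 °C; aq potassium sodium tartrate
Reagents that add atoms: none
Why: 1,2-Reduction of the conjugated ester by the aluminium hydride at low temperature leaves both alkene geometries untouched.

**Step 5**
Reactants: 10 (2E,4E)-5-[4-(TBSO)phenyl]penta-2,4-dien-1-ol
Product: 11 (2E,4E)-5-[4-(TBSO)phenyl]penta-2,4-dien-1-yl N,N-diisopropylcarbamate
Conditions: i-Pr2NCOCl, pyridine, 80 °C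
Reagents that add atoms: N,N-diisopropylcarbamoyl chloride, CC(C)N(C(C)C)C(Cl)=O
Why: O-Carbamoylation installs the hindered Hoppe carbamate that directs and stabilises the later α-lithiations and resists nucleophilic attack.

**Step 6 (key step)**
Reactants: 11 (2E,4E)-5-[4-(TBSO)phenyl]penta-2,4-dien-1-yl N,N-diisopropylcarbamate; 3 4-[4-(TBSO)phenyl]butanal
Product: 14 (1Z,3R,4S)-4-hydroxy-7-[4-(TBSO)phenyl]-3-{(E)-2-[4-(TBSO)phenyl]ethenyl}hept-1-en-1-yl N,N-diisopropylcarbamate, via lithiated carbamate 12 (not isolated), via allyltitanium 13 (not isolated)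
Conditions: n-BuLi, sparteine (the antipode that furnishes the (3R,4S) adduct), toluene, −78 °C; then Ti(OiPr)4, −78 °C; then 3, −78 to −40 °C; 2 M HCl
Reagents that add atoms: none
Why: Hoppe homoaldol reaction: n-BuLi/sparteine gives the (R)-α-lithio carbamate (a lithiation of the type known for the 2-butenyl carbamate), lithium–titanium exchange inverts to the (S)-titanium species, and the aldehyde adds at the γ-carbon (C3') on the titanium-bearing face through a chair transition state (aldehyde chain equatorial, OCb axial), which gives the (Z)-anti adduct with C3' (R) and C4' (S).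

**Step 7**
Reactants: 14 (1Z,3R,4S)-4-hydroxy-7-[4-(TBSO)phenyl]-3-{(E)-2-[4-(TBSO)phenyl]ethenyl}hept-1-en-1-yl N,N-diisopropylcarbamate
Product: 15 (1Z,3R,4S)-4-(TBSO)-7-[4-(TBSO)phenyl]-3-{(E)-2-[4-(TBSO)phenyl]ethenyl}hept-1-en-1-yl N,N-diisopropylcarbamate
Conditions: TBSOTf, 2,6-lutidine, CH2Cl2, −78 °C to 0 °C; aq NaHCO3
Reagents that add atoms: tert-butyldimethylsilyl trifluoromethanesulfonate, CC(C)(C)[Si](C)(C)OS(=O)(=O)C(F)(F)F
Why: Silylation of the hindered secondary alcohol blocks the C4' oxygen, which would otherwise capture the aldehyde in step 9 and give a tetrahydrofuran.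

**Step 8**
Reactants: 15 (1Z,3R,4S)-4-(TBSO)-7-[4-(TBSO)phenyl]-3-{(E)-2-[4-(TBSO)phenyl]ethenyl}hept-1-en-1-yl N,N-diisopropylcarbamate; 6 (2S)-2-{2-[4-(TBSO)phenyl]ethyl}oxirane
Product: 17 (3S,5Z,7R,8S)-8-(TBSO)-3-hydroxy-1,11-bis[4-(TBSO)phenyl]-7-{(E)-2-[4-(TBSO)phenyl]ethenyl}undec-5-en-5-yl N,N-diisopropylcarbamate, via vinyllithium 16 (not isolated)
Conditions: s-BuLi, TMEDA, THF, −78 °C, 45 min; then 6, BF3·OEt2 (3 equiv), −78 °C; aq NH4Cl
Reagents that add atoms: none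
Why: Carbamate-directed α-lithiation of the enol carbamate gives a configurationally stable vinyllithium (acyl anion equivalent of C4) that opens the BF3-activated epoxide at its CH2 terminus; the alkene geometry is retained and C6 comes unchanged from 6.

**Step 9**
Reactants: 17 (3S,5Z,7R,8S)-8-(TBSO)-3-hydroxy-1,11-bis[4-(TBSO)phenyl]-7-{(E)-2-[4-(TBSO)phenyl]ethenyl}undec-5-en-5-yl N,N-diisopropylcarbamate; 7 4-(TBSO)benzaldehyde
Product: 19 (2S,3R,6S)-3-[(1E,3R,4S)-4-(TBSO)-1,7-bis[4-(TBSO)phenyl]hept-1-en-3-yl]-2-[4-(TBSO)phenyl]-6-{2-[4-(TBSO)phenyl]ethyl}oxan-4-one, via oxocarbenium ion 18 (not isolated)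
Conditions: 7 (1.5 equiv), BF3·OEt2 (2 equiv), 2,6-di-tert-butyl-4-methylpyridine (0.5 equiv), CH2Cl2, −78 to −40 °C; aq NaHCO3
Reagents that add atoms: none
Why: Proposed new method: the C6 hydroxyl and aldehyde 7 condense to an (E)-oxocarbenium ion that is captured 6-endo by the β-carbon (C3) of the (Z)-enol carbamate through a chair transition state with the C6 chain, C2 aryl and C3 side chain all equatorial (2,6-cis and 2,3-trans, so C2 and C3 are set from C6, and C3 is also the thermodynamic epimer), and the carbamoyloxy carbenium ion then loses its carbamoyl group to fluoride to give the ketone; the closest known reactions are the silyl enol ether Prins cyclisation to oxan-4-ones and the BF3-mediated condensation of γ-hydroxy enol carbamates with aldehydes to tetrahydrofurans.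

**Step 10**
Reactants: 19 (2S,3R,6S)-3-[(1E,3R,4S)-4-(TBSO)-1,7-bis[4-(TBSO)phenyl]hept-1-en-3-yl]-2-[4-(TBSO)phenyl]-6-{2-[4-(TBSO)phenyl]ethyl}oxan-4-one
Product: 20 (2S,3S,4S,6S)-3-[(1E,3R,4S)-4-(TBSO)-1,7-bis[4-(TBSO)phenyl]hept-1-en-3-yl]-2-[4-(TBSO)phenyl]-6-{2-[4-(TBSO)phenyl]ethyl}oxan-4-ol
Conditions: LiBH(s-Bu)3, THF, −78 °C; aq NH4Cl
Reagents that add atoms: none
Why: The bulky trialkylborohydride attacks the chair oxan-4-one from the equatorial direction and gives the axial (4S) alcohol, cis to the equatorial C3 substituent.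

**Step 11**
Reactants: 20 (2S,3S,4S,6S)-3-[(1E,3R,4S)-4-(TBSO)-1,7-bis[4-(TBSO)phenyl]hept-1-en-3-yl]-2-[4-(TBSO)phenyl]-6-{2-[4-(TBSO)phenyl]ethyl}oxan-4-ol
Product: 21 (2S,3S,4S,6S)-3-[(1E,3R,4S)-4-hydroxy-1,7-bis(4-hydroxyphenyl)hept-1-en-3-yl]-2-(4-hydroxyphenyl)-6-[2-(4-hydroxyphenyl)ethyl]oxan-4-ol
Conditions: Bu4NF, AcOH (1:1, excess), THF, 0 °C to rt
Reagents that add atoms: none
Why: Fluoride cleaves the four aryl and one alkyl silyl ethers; acetic acid buffering keeps the phenols protonated so the para-hydroxybenzylic C2–O1 bond is not opened via a quinone methide.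

**Compound list**
1 | tert-butyl(4-iodophenoxy)dimethylsilane | CC(C)(C)[Si](C)(C)Oc1ccc(I)cc1 | starting material
2 | but-3-en-1-ol | C=CCCO | starting material
3 | 4-[4-(TBSO)phenyl]butanal | CC(C)(C)[Si](C)(C)Oc1ccc(CCCC=O)cc1 | intermediate
4 | (2R)-2-chloro-4-[4-(TBSO)phenyl]butanal | CC(C)(C)[Si](C)(C)Oc1ccc(CC[C@@H](Cl)C=O)cc1 | intermediate
5 | (2R)-2-chloro-4-[4-(TBSO)phenyl]butan-1-ol | CC(C)(C)[Si](C)(C)Oc1ccc(CC[C@@H](Cl)CO)cc1 | intermediate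
6 | (2S)-2-{2-[4-(TBSO)phenyl]ethyl}oxirane | CC(C)(C)[Si](C)(C)Oc1ccc(CC[C@H]2CO2)cc1 | intermediate
7 | 4-(tert-butyldimethylsilyloxy)benzaldehyde | CC(C)(C)[Si](C)(C)Oc1ccc(C=O)cc1 | starting material
8 | ethyl (2E)-4-(diethoxyphosphoryl)but-2-enoate | CCOC(=O)/C=C/CP(=O)(OCC)OCC | starting material
9 | ethyl (2E,4E)-5-[4-(TBSO)phenyl]penta-2,4-dienoate | CCOC(=O)/C=C/C=C/c1ccc(O[Si](C)(C)C(C)(C)C)cc1 | intermediate
10 | (2E,4E)-5-[4-(TBSO)phenyl]penta-2,4-dien-1-ol | OC/C=C/C=C/c1ccc(O[Si](C)(C)C(C)(C)C)cc1 | intermediate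
11 | (2E,4E)-5-[4-(TBSO)phenyl]penta-2,4-dien-1-yl N,N-diisopropylcarbamate | CC(C)N(C(C)C)C(=O)OC/C=C/C=C/c1ccc(O[Si](C)(C)C(C)(C)C)cc1 | intermediate
12 | (1R,2E,4E)-1-lithio derivative of 11 (Li on the OCb-bearing carbon; sparteine complex) | [Li][C@@H](OC(=O)N(C(C)C)C(C)C)/C=C/C=C/c1ccc(O[Si](C)(C)C(C)(C)C)cc1 | intermediate
13 | (1S,2E,4E)-1-[tri(isopropoxy)titanio] derivative of 11 | CC(C)O[Ti](OC(C)C)(OC(C)C)[C@H](OC(=O)N(C(C)C)C(C)C)/C=C/C=C/c1ccc(O[Si](C)(C)C(C)(C)C)cc1 | intermediate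
14 | (1Z,3R,4S)-4-hydroxy-7-[4-(TBSO)phenyl]-3-{(E)-2-[4-(TBSO)phenyl]ethenyl}hept-1-en-1-yl N,N-diisopropylcarbamate | CC(C)(C)[Si](C)(C)Oc1ccc(/C=C/[C@H](/C=C\OC(=O)N(C(C)C)C(C)C)[C@@H](O)CCCc2ccc(O[Si](C)(C)C(C)(C)C)cc2)cc1 | intermediate
15 | (1Z,3R,4S)-4-(TBSO)-7-[4-(TBSO)phenyl]-3-{(E)-2-[4-(TBSO)phenyl]ethenyl}hept-1-en-1-yl N,N-diisopropylcarbamate | CC(C)(C)[Si](C)(C)Oc1ccc(/C=C/[C@H](/C=C\OC(=O)N(C(C)C)C(C)C)[C@@H](O[Si](C)(C)C(C)(C)C)CCCc2ccc(O[Si](C)(C)C(C)(C)C)cc2)cc1 | intermediate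
16 | (1Z,3R,4S)-1-lithio derivative of 15 (Li replaces the vinylic H on the OCb-bearing carbon) | CC(C)(C)[Si](C)(C)Oc1ccc(/C=C/[C@H](/C=C(/[Li])OC(=O)N(C(C)C)C(C)C)[C@@H](O[Si](C)(C)C(C)(C)C)CCCc2ccc(O[Si](C)(C)C(C)(C)C)cc2)cc1 | intermediate
17 | (3S,5Z,7R,8S)-8-(TBSO)-3-hydroxy-1,11-bis[4-(TBSO)phenyl]-7-{(E)-2-[4-(TBSO)phenyl]ethenyl}undec-5-en-5-yl N,N-diisopropylcarbamate | CC(C)(C)[Si](C)(C)Oc1ccc(/C=C/[C@H](/C=C(\OC(=O)N(C(C)C)C(C)C)C[C@@H](O)CCc2ccc(O[Si](C)(C)C(C)(C)C)cc2)[C@@H](O[Si](C)(C)C(C)(C)C)CCCc2ccc(O[Si](C)(C)C(C)(C)C)cc2)cc1 | intermediate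
18 | oxocarbenium ion of 17 and 7 (C6–O+=CH–aryl) | CC(C)(C)[Si](C)(C)Oc1ccc(/C=C/[C@H](/C=C(\OC(=O)N(C(C)C)C(C)C)C[C@@H]([O+]=Cc2ccc(O[Si](C)(C)C(C)(C)C)cc2)CCc2ccc(O[Si](C)(C)C(C)(C)C)cc2)[C@@H](O[Si](C)(C)C(C)(C)C)CCCc2ccc(O[Si](C)(C)C(C)(C)C)cc2)cc1 | intermediate
19 | (2S,3R,6S)-3-[(1E,3R,4S)-4-(TBSO)-1,7-bis[4-(TBSO)phenyl]hept-1-en-3-yl]-2-[4-(TBSO)phenyl]-6-{2-[4-(TBSO)phenyl]ethyl}oxan-4-one | CC(C)(C)[Si](C)(C)Oc1ccc(/C=C/[C@H]([C@@H]2[C@@H](c3ccc(O[Si](C)(C)C(C)(C)C)cc3)O[C@@H](CCc3ccc(O[Si](C)(C)C(C)(C)C)cc3)CC2=O)[C@@H](O[Si](C)(C)C(C)(C)C)CCCc2ccc(O[Si](C)(C)C(C)(C)C)cc2)cc1 | intermediate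
20 | (2S,3S,4S,6S)-3-[(1E,3R,4S)-4-(TBSO)-1,7-bis[4-(TBSO)phenyl]hept-1-en-3-yl]-2-[4-(TBSO)phenyl]-6-{2-[4-(TBSO)phenyl]ethyl}oxan-4-ol | CC(C)(C)[Si](C)(C)Oc1ccc(/C=C/[C@H]([C@@H]2[C@@H](c3ccc(O[Si](C)(C)C(C)(C)C)cc3)O[C@@H](CCc3ccc(O[Si](C)(C)C(C)(C)C)cc3)C[C@@H]2O)[C@@H](O[Si](C)(C)C(C)(C)C)CCCc2ccc(O[Si](C)(C)C(C)(C)C)cc2)cc1 | intermediate
21 | (2S,3S,4S,6S)-3-[(1E,3R,4S)-4-hydroxy-1,7-bis(4-hydroxyphenyl)hept-1-en-3-yl]-2-(4-hydroxyphenyl)-6-[2-(4-hydroxyphenyl)ethyl]oxan-4-ol | Oc1ccc(/C=C/[C@H]([C@@H]2[C@@H](c3ccc(O)cc3)O[C@@H](CCc3ccc(O)cc3)C[C@@H]2O)[C@@H](O)CCCc2ccc(O)cc2)cc1 | target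

**Totals**
Total step count: 11. Longest linear sequence: 9 steps (steps 3, 4, 5, 6, 7, 8, 9, 10, 11).

**Three steps most likely to fail**

Step 6. The lithiated carbamate is an aryl-conjugated pentadienyl anion, so the sparteine complex may be configurationally labile (lower enantiomeric purity) and α- or ε-attack may compete with the γ-addition. The sense of induction is not assigned in advance. Any minor enantiomer of 14 becomes a separable diastereomer once it is joined to enantiopure 6 in step 8. Fallback, setting out from 3 and coming back at 14: commercial (2E)-penta-2,4-dien-1-ol is carbamoylated (i-Pr2NCOCl, pyridine, 80 °C) to (2E)-penta-2,4-dien-1-yl N,N-diisopropylcarbamate F1, the non-aryl analogue closest to the well-understood 2-butenyl case. The same lithiation, titanation and addition to 3, with whichever sparteine antipode delivers the required configuration, gives (1Z,3R,4S)-3-ethenyl-4-hydroxy-7-[4-(TBSO)phenyl]hept-1-en-1-yl N,N-diisopropylcarbamate F2. The aryl group is then attached by cross-metathesis of the terminal vinyl group with tert-butyldimethyl(4-vinylphenoxy)silane (second-generation Hoveyda–Grubbs catalyst, CH2Cl2, 40 °C), which gives 14 with the E styrene.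

Step 8. The doubly allylic C3'–H may be deprotonated in competition with the vinylic C–H, the vinyllithium may undergo carbamoyl migration, and TMEDA competes for BF3. Fallback, setting out from 15 and coming back at 19: the enol carbamate is exchanged for a classical acyl anion equivalent. Propane-1,3-dithiol and BF3·OEt2 (CH2Cl2, −20 °C) convert 15 into 2-[(2S,3S)-3-(TBSO)-6-[4-(TBSO)phenyl]-2-{(E)-2-[4-(TBSO)phenyl]ethenyl}hexyl]-1,3-dithiane F3. Deprotonation with n-BuLi (THF, −30 °C) and alkylation with epoxide 6 gives (2S)-1-{2-[(2S,3S)-3-(TBSO)-6-[4-(TBSO)phenyl]-2-{(E)-2-[4-(TBSO)phenyl]ethenyl}hexyl]-1,3-dithian-2-yl}-4-[4-(TBSO)phenyl]butan-2-ol F4. MeI and CaCO3 in aqueous MeCN unmask (3S,7S,8S)-8-(TBSO)-3-hydroxy-1,11-bis[4-(TBSO)phenyl]-7-{(E)-2-[4-(TBSO)phenyl]ethenyl}undecan-5-one F5. F5 and 7 are then condensed with BF3·OEt2 (CH2Cl2, −40 °C); only the C3 enol can reach the oxocarbenium carbon through a six-membered transition state (acid-mediated Maitland–Japp-type closure), which gives 19.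

Step 9. The enol carbamate has not been used in a 6-endo closure before; direct condensation with the electron-rich aldehyde may be slow, or acetal formation and attack on the electron-rich styrene may compete. Fallback, setting out from 17 and coming back at 19 (segment-coupling Prins): 17 is esterified with 4-(tert-butyldimethylsilyloxy)benzoic acid (DCC, DMAP, CH2Cl2) to (3S,5Z,7R,8S)-5-(N,N-diisopropylcarbamoyloxy)-8-(TBSO)-1,11-bis[4-(TBSO)phenyl]-7-{(E)-2-[4-(TBSO)phenyl]ethenyl}undec-5-en-3-yl 4-(TBSO)benzoate F6. Reduction with i-Bu2AlH (−78 °C) and in situ acetylation (Ac2O, pyridine, DMAP) gives (3S,5Z,7R,8S)-3-{acetoxy[4-(TBSO)phenyl]methoxy}-8-(TBSO)-1,11-bis[4-(TBSO)phenyl]-7-{(E)-2-[4-(TBSO)phenyl]ethenyl}undec-5-en-5-yl N,N-diisopropylcarbamate F7 as both acetal epimers. SnBr4 or BF3·OEt2 (CH2Cl2, −78 °C) ionises the acetate to oxocarbenium ion 18 without free aldehyde or water, and cyclisation gives 19.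

**Further compounds**
F1 | step 6 | (2E)-penta-2,4-dien-1-yl N,N-diisopropylcarbamate | C=C/C=C/COC(=O)N(C(C)C)C(C)C
F2 | step 6 | (1Z,3R,4S)-3-ethenyl-4-hydroxy-7-[4-(TBSO)phenyl]hept-1-en-1-yl N,N-diisopropylcarbamate | C=C[C@H](/C=C\OC(=O)N(C(C)C)C(C)C)[C@@H](O)CCCc1ccc(O[Si](C)(C)C(C)(C)C)cc1
F3 | step 8 | 2-[(2S,3S)-3-(TBSO)-6-[4-(TBSO)phenyl]-2-{(E)-2-[4-(TBSO)phenyl]ethenyl}hexyl]-1,3-dithiane | CC(C)(C)[Si](C)(C)Oc1ccc(/C=C/[C@H](CC2SCCCS2)[C@@H](O[Si](C)(C)C(C)(C)C)CCCc2ccc(O[Si](C)(C)C(C)(C)C)cc2)cc1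
F4 | step 8 | (2S)-1-{2-[(2S,3S)-3-(TBSO)-6-[4-(TBSO)phenyl]-2-{(E)-2-[4-(TBSO)phenyl]ethenyl}hexyl]-1,3-dithian-2-yl}-4-[4-(TBSO)phenyl]butan-2-ol | CC(C)(C)[Si](C)(C)Oc1ccc(/C=C/[C@H](CC2(C[C@@H](O)CCc3ccc(O[Si](C)(C)C(C)(C)C)cc3)SCCCS2)[C@@H](O[Si](C)(C)C(C)(C)C)CCCc2ccc(O[Si](C)(C)C(C)(C)C)cc2)cc1
F5 | step 8 | (3S,7S,8S)-8-(TBSO)-3-hydroxy-1,11-bis[4-(TBSO)phenyl]-7-{(E)-2-[4-(TBSO)phenyl]ethenyl}undecan-5-one | CC(C)(C)[Si](C)(C)Oc1ccc(/C=C/[C@H](CC(=O)C[C@@H](O)CCc2ccc(O[Si](C)(C)C(C)(C)C)cc2)[C@@H](O[Si](C)(C)C(C)(C)C)CCCc2ccc(O[Si](C)(C)C(C)(C)C)cc2)cc1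
F6 | step 9 | (3S,5Z,7R,8S)-5-(N,N-diisopropylcarbamoyloxy)-8-(TBSO)-1,11-bis[4-(TBSO)phenyl]-7-{(E)-2-[4-(TBSO)phenyl]ethenyl}undec-5-en-3-yl 4-(TBSO)benzoate | CC(C)(C)[Si](C)(C)Oc1ccc(/C=C/[C@H](/C=C(\OC(=O)N(C(C)C)C(C)C)C[C@@H](OC(=O)c2ccc(O[Si](C)(C)C(C)(C)C)cc2)CCc2ccc(O[Si](C)(C)C(C)(C)C)cc2)[C@@H](O[Si](C)(C)C(C)(C)C)CCCc2ccc(O[Si](C)(C)C(C)(C)C)cc2)cc1
F7 | step 9 | (3S,5Z,7R,8S)-3-{acetoxy[4-(TBSO)phenyl]methoxy}-8-(TBSO)-1,11-bis[4-(TBSO)phenyl]-7-{(E)-2-[4-(TBSO)phenyl]ethenyl}undec-5-en-5-yl N,N-diisopropylcarbamate (both acetal epimers) | CC(C)(C)[Si](C)(C)Oc1ccc(/C=C/[C@H](/C=C(\OC(=O)N(C(C)C)C(C)C)C[C@@H](OC(OC(C)=O)c2ccc(O[Si](C)(C)C(C)(C)C)cc2)CCc2ccc(O[Si](C)(C)C(C)(C)C)cc2)[C@@H](O[Si](C)(C)C(C)(C)C)CCCc2ccc(O[Si](C)(C)C(C)(C)C)cc2)cc1
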